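**Retrosynthetic overview**

- The strategy rests on ring C: a benzene ring with oxygen on C3, C4 and C5 and the C7–C8–C9 triol chain on C1, that is, a 5-alkylresorcinol with one more oxygen on C4. This is the folded, aromatised form of a 3,5,7-tricarbonyl chain whose central carbon carries the ring A aryloxy group and whose last ketone is bonded to C7.
- The target is reached from a ring C benzodioxinone (a masked resorcylic acid) by saponification/decarboxylation, double O-methylation, hydrogenolysis of two benzyl ethers and acetonide hydrolysis.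
- The benzodioxinone comes from an aryloxy diketo-dioxinone by base-induced aldol aromatisation, which forms the C1–C6 bond and closes ring C.
- The diketo-dioxinone comes from the dianion of an aryloxy keto-dioxinone (ring A phenol, 6-chloromethyl dioxinone, acetyl chloride) and a Weinreb amide made from D-tartrate acetonide, which supplies C7, C8 and C9.
- Ring order: the phenyl ring is bought and joined to ring A (also bought) by Suzuki coupling; ring C is the only ring built and it is formed last.

Key step: step 11

Remark on numbering: ring C carbons are C1 (bearing the chain), C2/C6 (CH), C3/C5 (OMe) and C4 (O-aryl); the chain is C7 (benzylic), C8, C9. The target is (7R,8R).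

Remark on the chemistry: the aryloxy-bearing methine of the keto-dioxinone and the diketo-dioxinone is freely enolisable, so it is written without configuration; it becomes the sp2 carbon C4 in the key step. The acetonide of dimethyl D-tartrate is taken as a purchased starting material.

**Route**

Step 1
Reactants: 1 5-bromo-2-hydroxy-3-methoxybenzaldehyde
Product: 2 2-(benzyloxy)-5-bromo-3-methoxybenzaldehyde
Conditions: BnBr, K2CO3, DMF, rt
Reagents that add atoms: benzyl bromide, BrCc1ccccc1
Why: Williamson ether synthesis, in which the phenoxide of the ortho-formyl phenol displaces bromide from benzyl bromide, should give the benzyl ether that is later removed together with the C9 benzyl ether.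

Step 2
Reactants: 2 2-(benzyloxy)-5-bromo-3-methoxybenzaldehyde; 3 phenylboronic acid
Product: 4 2-(benzyloxy)-3-methoxy-5-phenylbenzaldehyde
Conditions: Pd(PPh3)4 (cat.), K2CO3, dioxane/H2O, 90 °C
Reagents that add atoms: none
Why: Suzuki–Miyaura coupling of an aryl bromide under zerovalent palladium catalysis is general and should tolerate the aldehyde and the benzyl ether.

Step 3
Reactants: 4 2-(benzyloxy)-3-methoxy-5-phenylbenzaldehyde
Product: 6 2-(benzyloxy)-3-methoxy-5-phenylphenol, via aryl formate 5 (not isolated)
Conditions: mCPBA, CH2Cl2, 0 °C to rt; then K2CO3, MeOH, rt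
Reagents that add atoms: meta-chloroperbenzoic acid, OOC(=O)c1cccc(Cl)c1
Why: Baeyer–Villiger (Dakin-type) oxidation, in which the electron-rich aryl group with its ortho benzyloxy substituent migrates to oxygen, should give the aryl formate, which mild methanolysis cleaves to the phenol.

Step 4
Reactants: 7 2,2,6-trimethyl-4H-1,3-dioxin-4-one
Product: 8 6-(chloromethyl)-2,2-dimethyl-4H-1,3-dioxin-4-one
Conditions: LDA, THF, −78 °C; then C2Cl6, −78 to −50 °C
Reagents that add atoms: hexachloroethane, ClC(Cl)(Cl)C(Cl)(Cl)Cl
Why: γ-deprotonation of the dioxinone gives the lithium dienolate, whose γ-carbon is chlorinated by hexachloroethane, a known way to this chloride.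

Step 5
Reactants: 6 2-(benzyloxy)-3-methoxy-5-phenylphenol; 8 6-(chloromethyl)-2,2-dimethyl-4H-1,3-dioxin-4-one
Product: 9 6-{[2-(benzyloxy)-3-methoxy-5-phenylphenoxy]methyl}-2,2-dimethyl-4H-1,3-dioxin-4-one
Conditions: K2CO3, DMF, rt
Reagents that add atoms: none
Why: Williamson SN2 displacement of the activated primary chloride by the phenoxide should place the ring A oxygen on the carbon that becomes C4 of ring C.

Step 6
Reactants: 9 6-{[2-(benzyloxy)-3-methoxy-5-phenylphenoxy]methyl}-2,2-dimethyl-4H-1,3-dioxin-4-one
Product: 10 6-{1-[2-(benzyloxy)-3-methoxy-5-phenylphenoxy]-2-oxopropyl}-2,2-dimethyl-4H-1,3-dioxin-4-one (aryloxy methine undefined)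
Conditions: LiHMDS (1.05 equiv), THF, −78 °C; then AcCl (0.5 equiv), −78 °C; aq. NH4Cl; unreacted 9 recovered and recycled
Reagents that add atoms: acetyl chloride, CC(Cl)=O
Why: Claisen-type γ-C-acylation of a dioxinone lithium dienolate by an acid chloride should give the keto-dioxinone, with half an equivalent of acetyl chloride because the more acidic product takes up a second equivalent of dienolate.

Step 7
Reactants: 11 dimethyl (4S,5S)-2,2-dimethyl-1,3-dioxolane-4,5-dicarboxylate (dimethyl 2,3-O-isopropylidene-D-tartrate)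
Product: 12 methyl (4S,5R)-5-(hydroxymethyl)-2,2-dimethyl-1,3-dioxolane-4-carboxylate
Conditions: NaBH4 (0.6 equiv), MeOH, 0 °C to rt; aq. NH4Cl; diol and unreacted diester separated
Reagents that add atoms: none
Why: partial borohydride reduction of the α-alkoxy-activated diester with limiting hydride should stop largely at the hydroxy ester, and since the two esters are equivalent by C2 symmetry a single mono-alcohol forms with both stereocentres untouched.

Step 8
Reactants: 12 methyl (4S,5R)-5-(hydroxymethyl)-2,2-dimethyl-1,3-dioxolane-4-carboxylate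
Product: 13 methyl (4S,5R)-5-[(benzyloxy)methyl]-2,2-dimethyl-1,3-dioxolane-4-carboxylate
Conditions: BnBr, Ag2O, CH2Cl2, rt, dark
Reagents that add atoms: benzyl bromide, BrCc1ccccc1
Why: silver oxide-promoted O-benzylation runs without strong base, so the ester α-centre (future C7) should neither epimerise nor eliminate.

Step 9
Reactants: 13 methyl (4S,5R)-5-[(benzyloxy)methyl]-2,2-dimethyl-1,3-dioxolane-4-carboxylate
Product: 14 (4S,5R)-5-[(benzyloxy)methyl]-N-methoxy-N,2,2-trimethyl-1,3-dioxolane-4-carboxamide
Conditions: MeNH(OMe)·HCl, iPrMgCl, THF, −20 to 0 °C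
Reagents that add atoms: N,O-dimethylhydroxylamine hydrochloride, CNOC.Cl
Why: direct aminolysis of the ester by the chloromagnesium amide of N,O-dimethylhydroxylamine (Weinreb amide formation) is fast at low temperature and should leave the α-alkoxy centre intact.

Step 10
Reactants: 10 6-{1-[2-(benzyloxy)-3-methoxy-5-phenylphenoxy]-2-oxopropyl}-2,2-dimethyl-4H-1,3-dioxin-4-one; 14 (4S,5R)-5-[(benzyloxy)methyl]-N-methoxy-N,2,2-trimethyl-1,3-dioxolane-4-carboxamide
Product: 15 6-{1-[2-(benzyloxy)-3-methoxy-5-phenylphenoxy]-4-[(4S,5R)-5-[(benzyloxy)methyl]-2,2-dimethyl-1,3-dioxolan-4-yl]-2,4-dioxobutyl}-2,2-dimethyl-4H-1,3-dioxin-4-one (aryloxy methine undefined)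
Conditions: 10, LDA (2.1 equiv), THF, −78 °C; then 14, −78 to −30 °C; aq. NH4Cl; crude 15 taken on quickly
Reagents that add atoms: none
Why: Claisen-type acylation of the keto-dioxinone dianion at its terminal methyl carbon by a Weinreb amide should give the diketo-dioxinone, because the chelated tetrahedral intermediate holds until work-up and so prevents over-addition and shields C7 from enolisation.

Step 11
Reactants: 15 diketo-dioxinone (as named in step 10)
Product: 16 8-[2-(benzyloxy)-3-methoxy-5-phenylphenoxy]-5-[(4R,5R)-5-[(benzyloxy)methyl]-2,2-dimethyl-1,3-dioxolan-4-yl]-7-hydroxy-2,2-dimethyl-4H-1,3-benzodioxin-4-one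
Conditions: Et3N (excess), CH2Cl2, rt
Reagents that add atoms: none
Why: Et3N removes the proton of the aryloxy methine, which is activated by both the dioxinone and the adjacent ketone, and the resulting extended enolate attacks the terminal ketone next to C7 through dioxinone C5; loss of water from the aldol adduct and enolisation of the remaining ketone then give aromatic ring C with the new C1–C6 bond. The closest known reaction type is the amine- or carbonate-induced aromatisation of diketo-dioxinones to 7-hydroxybenzodioxinones (isopropylidene-protected resorcylates), which also works with a substituent on the carbon between dioxinone and ketone. Ring C closes in a 6-(enolendo)-exo-trig aldol mode, which is favoured. No stereocentre is created: the aryloxy methine becomes the sp2 carbon C4, and C7 and C8 are carried through from D-tartrate. The step needs C-aldol closure, not O-cyclisation to a pyranone or acyl transfer, and it must not enolise C7. The dioxinone does not acylate at room temperature because acylketene release needs heat, the two 1,3-dicarbonyl sites are far more acidic than C7–H and take up the weak base, and the trans-dioxolane is in any case the more stable isomer.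

Step 12
Reactants: 16 ring C benzodioxinone (as named in step 11)
Product: 18 2-[2-(benzyloxy)-3-methoxy-5-phenylphenoxy]-5-[(4R,5R)-5-[(benzyloxy)methyl]-2,2-dimethyl-1,3-dioxolan-4-yl]benzene-1,3-diol, via resorcylic acid 17 (not isolated)
Conditions: KOH, MeOH/H2O, 110 °C, sealed tube, Ar; then aq. NH4Cl
Reagents that add atoms: none
Why: hydroxide opens the benzodioxinone (saponification), and the resulting 2,4-dihydroxy-6-alkylbenzoic acid, whose carboxyl group is ortho and para to hydroxyls, should lose CO2 on heating by ipso-protonation (decarboxylation of resorcylic acids), while the benzyl ethers, acetonide and diaryl ether are stable to base.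

Step 13
Reactants: 18 resorcinol (as named in step 12)
Product: 19 (4R,5R)-4-{4-[2-(benzyloxy)-3-methoxy-5-phenylphenoxy]-3,5-dimethoxyphenyl}-5-[(benzyloxy)methyl]-2,2-dimethyl-1,3-dioxolane
Conditions: MeI, K2CO3, DMF, rt
Reagents that add atoms: iodomethane, CI
Why: Williamson O-methylation of both phenols, which are equivalent in ring C, should install the C3 and C5 methoxy groups while the ring A oxygen stays benzylated.

Step 14
Reactants: 19 dimethyl ether (as named in step 13)
Product: 20 [(4R,5R)-5-[4-(2-hydroxy-3-methoxy-5-phenylphenoxy)-3,5-dimethoxyphenyl]-2,2-dimethyl-1,3-dioxolan-4-yl]methanol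
Conditions: H2 (1 atm), Pd/C, EtOAc/EtOH, rt
Reagents that add atoms: none
Why: catalytic hydrogenolysis cleaves the aryl and the alkyl benzyl ether, and under neutral conditions the benzylic C7–O bond held in the dioxolane should react much more slowly and be kept.

Step 15
Reactants: 20 acetonide (as named in step 14)
Product: 21 (1R,2R)-1-[4-(2-hydroxy-3-methoxy-5-phenylphenoxy)-3,5-dimethoxyphenyl]propane-1,2,3-triol
Conditions: AcOH/H2O (4:1), 45 °C
Reagents that add atoms: none
Why: acid-catalysed hydrolysis of the isopropylidene acetal goes through an oxocarbenium ion at the acetal carbon, so the C7–O and C8–O bonds are not broken and both configurations should be retained.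

**Compound list**

1 | 5-bromo-2-hydroxy-3-methoxybenzaldehyde | COc1cc(Br)cc(C=O)c1O | starting material
2 | 2-(benzyloxy)-5-bromo-3-methoxybenzaldehyde | COc1cc(Br)cc(C=O)c1OCc1ccccc1 | intermediate
3 | phenylboronic acid | OB(O)c1ccccc1 | starting material
4 | 2-(benzyloxy)-3-methoxy-5-phenylbenzaldehyde | COc1cc(-c2ccccc2)cc(C=O)c1OCc1ccccc1 | intermediate
5 | 2-(benzyloxy)-3-methoxy-5-phenylphenyl formate (not isolated) | COc1cc(-c2ccccc2)cc(OC=O)c1OCc1ccccc1 | intermediate
6 | 2-(benzyloxy)-3-methoxy-5-phenylphenol | COc1cc(-c2ccccc2)cc(O)c1OCc1ccccc1 | intermediate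
7 | 2,2,6-trimethyl-4H-1,3-dioxin-4-one | CC1=CC(=O)OC(C)(C)O1 | starting material
8 | 6-(chloromethyl)-2,2-dimethyl-4H-1,3-dioxin-4-one | ClCC1=CC(=O)OC(C)(C)O1 | intermediate
9 | 6-{[2-(benzyloxy)-3-methoxy-5-phenylphenoxy]methyl}-2,2-dimethyl-4H-1,3-dioxin-4-one | CC1(C)OC(=O)C=C(O1)COc1cc(-c2ccccc2)cc(OC)c1OCc1ccccc1 | intermediate
10 | 6-{1-[2-(benzyloxy)-3-methoxy-5-phenylphenoxy]-2-oxopropyl}-2,2-dimethyl-4H-1,3-dioxin-4-one (methine undefined) | CC(=O)C(Oc1cc(-c2ccccc2)cc(OC)c1OCc1ccccc1)C1=CC(=O)OC(C)(C)O1 | intermediate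
11 | dimethyl (4S,5S)-2,2-dimethyl-1,3-dioxolane-4,5-dicarboxylate | COC(=O)[C@H]1OC(C)(C)O[C@@H]1C(=O)OC | starting material
12 | methyl (4S,5R)-5-(hydroxymethyl)-2,2-dimethyl-1,3-dioxolane-4-carboxylate | COC(=O)[C@H]1OC(C)(C)O[C@@H]1CO | intermediate
13 | methyl (4S,5R)-5-[(benzyloxy)methyl]-2,2-dimethyl-1,3-dioxolane-4-carboxylate | COC(=O)[C@H]1OC(C)(C)O[C@@H]1COCc1ccccc1 | intermediate
14 | (4S,5R)-5-[(benzyloxy)methyl]-N-methoxy-N,2,2-trimethyl-1,3-dioxolane-4-carboxamide | CON(C)C(=O)[C@H]1OC(C)(C)O[C@@H]1COCc1ccccc1 | intermediate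
15 | aryloxy diketo-dioxinone ending in the D-threonate acetonide (methine undefined) | CC1(C)OC(=O)C=C(O1)C(Oc1cc(-c2ccccc2)cc(OC)c1OCc1ccccc1)C(=O)CC(=O)[C@H]1OC(C)(C)O[C@@H]1COCc1ccccc1 | intermediate
16 | 8-aryloxy-7-hydroxy-5-[(4R,5R)-dioxolanyl]-2,2-dimethyl-4H-1,3-benzodioxin-4-one (ring C benzodioxinone) | CC1(C)OC(=O)c2c(O1)c(Oc1cc(-c3ccccc3)cc(OC)c1OCc1ccccc1)c(O)cc2[C@H]1OC(C)(C)O[C@@H]1COCc1ccccc1 | intermediate
17 | 3-[2-(benzyloxy)-3-methoxy-5-phenylphenoxy]-6-[(4R,5R)-5-[(benzyloxy)methyl]-2,2-dimethyl-1,3-dioxolan-4-yl]-2,4-dihydroxybenzoic acid (not isolated) | OC(=O)c1c(O)c(Oc2cc(-c3ccccc3)cc(OC)c2OCc2ccccc2)c(O)cc1[C@H]1OC(C)(C)O[C@@H]1COCc1ccccc1 | intermediate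
18 | 2-[2-(benzyloxy)-3-methoxy-5-phenylphenoxy]-5-[(4R,5R)-5-[(benzyloxy)methyl]-2,2-dimethyl-1,3-dioxolan-4-yl]benzene-1,3-diol | Oc1cc([C@H]2OC(C)(C)O[C@@H]2COCc2ccccc2)cc(O)c1Oc1cc(-c2ccccc2)cc(OC)c1OCc1ccccc1 | intermediate
19 | (4R,5R)-4-{4-[2-(benzyloxy)-3-methoxy-5-phenylphenoxy]-3,5-dimethoxyphenyl}-5-[(benzyloxy)methyl]-2,2-dimethyl-1,3-dioxolane | COc1cc([C@H]2OC(C)(C)O[C@@H]2COCc2ccccc2)cc(OC)c1Oc1cc(-c2ccccc2)cc(OC)c1OCc1ccccc1 | intermediate
20 | [(4R,5R)-5-[4-(2-hydroxy-3-methoxy-5-phenylphenoxy)-3,5-dimethoxyphenyl]-2,2-dimethyl-1,3-dioxolan-4-yl]methanol | COc1cc([C@H]2OC(C)(C)O[C@@H]2CO)cc(OC)c1Oc1cc(-c2ccccc2)cc(OC)c1O | intermediate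
21 | (1R,2R)-1-[4-(2-hydroxy-3-methoxy-5-phenylphenoxy)-3,5-dimethoxyphenyl]propane-1,2,3-triol | COc1cc(-c2ccccc2)cc(Oc2c(OC)cc([C@@H](O)[C@H](O)CO)cc2OC)c1O | target

**Step count and risks**

Total step count: 15. Longest linear sequence: 11 steps (steps 1, 2, 3, 5, 6, 10, 11, 12, 13, 14, 15).

Steps most likely to fail:

1. Step 11. The closure could go astray through O-cyclisation of a diketone enol onto the dioxinone, through slow attack on the hindered ketone beside the dioxolane, or through enolisation toward C7 with opening of the acetonide. The fallback sets out from 15 and separates ester formation from ring closure. Heating 15 in toluene with methanol at about 110 °C should release acetone and the acylketene, which methanol traps as the open-chain methyl 4-aryloxy-3,5,7-trioxoheptanoate F1. Cs2CO3 in MeOH at room temperature, followed by an acetic acid work-up, should then effect the aldol condensation of the β-keto ester carbon onto the terminal ketone and give the methyl resorcylate F2. Saponification and decarboxylation of F2 under the conditions of step 12 pass through acid 17 and come back to the route at resorcinol 18.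

2. Step 10. The dianion may form incompletely, may be acylated only slowly by the α-branched amide, or may act as a base on the amide α-proton with β-elimination of the acetonide oxygen. The fallback sets out from 14 and 10 and uses a more electrophilic partner. Reduction of 14 with LiAlH4 in THF at −78 °C should give the aldehyde (4S,5R)-5-[(benzyloxy)methyl]-2,2-dimethyl-1,3-dioxolane-4-carbaldehyde F3. Aldol addition of the dianion of 10 (LDA, THF, −78 °C) to F3 should give the β-hydroxy keto-dioxinone F4 as a mixture at the carbinol carbon, which does not matter. Dess–Martin oxidation of F4 should then give the 1,3-diketone and return to the route at 15.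

3. Step 6. The aryloxy-substituted dienolate may be acylated on oxygen or at the α-carbon, conversion may stall through proton exchange with the product, or the γ-oxygenated dienolate may decompose. The fallback sets out from 7 and 6 and forms the C–O bond last instead of the C–C bond. Acylation of the dienolate of 7 (LiHMDS, then AcCl) should give the known 2,2-dimethyl-6-(2-oxopropyl)-4H-1,3-dioxin-4-one F5. Chlorination of its doubly activated methylene with SO2Cl2 in CH2Cl2 at 0 °C should give 6-(1-chloro-2-oxopropyl)-2,2-dimethyl-4H-1,3-dioxin-4-one F6. SN2 displacement of this activated secondary chloride by phenol 6 (K2CO3, acetone) returns to the route at 10.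

**Further compounds**

F1 | step 11 | methyl 4-[2-(benzyloxy)-3-methoxy-5-phenylphenoxy]-7-[(4S,5R)-5-[(benzyloxy)methyl]-2,2-dimethyl-1,3-dioxolan-4-yl]-3,5,7-trioxoheptanoate | COC(=O)CC(=O)C(Oc1cc(-c2ccccc2)cc(OC)c1OCc1ccccc1)C(=O)CC(=O)[C@H]1OC(C)(C)O[C@@H]1COCc1ccccc1
F2 | step 11 | methyl 3-[2-(benzyloxy)-3-methoxy-5-phenylphenoxy]-6-[(4R,5R)-5-[(benzyloxy)methyl]-2,2-dimethyl-1,3-dioxolan-4-yl]-2,4-dihydroxybenzoate | COC(=O)c1c(O)c(Oc2cc(-c3ccccc3)cc(OC)c2OCc2ccccc2)c(O)cc1[C@H]1OC(C)(C)O[C@@H]1COCc1ccccc1
F3 | step 10 | (4S,5R)-5-[(benzyloxy)methyl]-2,2-dimethyl-1,3-dioxolane-4-carbaldehyde | O=C[C@H]1OC(C)(C)O[C@@H]1COCc1ccccc1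
F4 | step 10 | 6-{1-[2-(benzyloxy)-3-methoxy-5-phenylphenoxy]-4-[5-[(benzyloxy)methyl]-2,2-dimethyl-1,3-dioxolan-4-yl]-4-hydroxy-2-oxobutyl}-2,2-dimethyl-4H-1,3-dioxin-4-one (dioxolane configuration as in 14, carbinol and methine undefined) | CC1(C)OC(=O)C=C(O1)C(Oc1cc(-c2ccccc2)cc(OC)c1OCc1ccccc1)C(=O)CC(O)[C@H]1OC(C)(C)O[C@@H]1COCc1ccccc1
F5 | step 6 | 2,2-dimethyl-6-(2-oxopropyl)-4H-1,3-dioxin-4-one | CC(=O)CC1=CC(=O)OC(C)(C)O1
F6 | step 6 | 6-(1-chloro-2-oxopropyl)-2,2-dimethyl-4H-1,3-dioxin-4-one | CC(=O)C(Cl)C1=CC(=O)OC(C)(C)O1
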